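(The earlier runs and the new flask stem from a simulated flask with made-up constants, and the scatter is random.)

If Z fell by one steady first-order loss, two ways of measuring that loss would give one constant, so I measured it both ways.

in all of them: X 0.050 M (fed, over 2.5 h)

| run | J | temperature | remark | time |
|---|---|---|---|---|
| cedar | 0.35 mM | 30 °C | run made earlier |  |
| elm | 0.55 mM | 58 °C | run made earlier |  |
| alpha | 0.25 mM | 80 °C |  | 25 h |
| beta | 0.25 mM | 35 °C |  | 25 h |
| zeta | 0.25 mM | 65 °C |  | 25 h |
| gamma | 0.25 mM | 50 °C |  | 25 h |

| run | time / h | Z / % |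
|---|---|---|
| cedar | 15.0 | 19 |
| cedar | 40.0 | 60 |
| cedar | 72.0 | 75 |
| cedar | 192 | 50 |
| elm | 6.00 | 62 |
| elm | 15.0 | 59 |
| elm | 30.0 | 48 |
| elm | 40.0 | 45 |

(scatter of a reading: 1.5 percentage points)

- the flask that comes out highest in amount of Z, in percent of the X charged, or "all alike" when all lie within 1.5 percentage points (alpha / beta / zeta / gamma / all alike)
- Z at the end, in percent of the X charged, alpha
- Z at the end, in percent of the X charged, beta
- Z at the end, in percent of the X charged, zeta
- Z at the end, in percent of the X charged, gamma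



1. The first way was the falling limb. Treating the loss as pseudo-first-order, I took the logarithm of the fall in c_Z over the hours between readings. Cedar gave 0.00338 h⁻¹, and elm gave 0.00943 h⁻¹.

2. The second way was the balance. I divided what had left Z by the hours of Z, the area under the c_Z curve in units of the charge. In cedar the early readings gave an uptake constant of 0.0282 h⁻¹, so about 16.2 % of X stood at 72.0 h. That left 8.79 % shed over 32.9 h of Z, which gave 0.00267 h⁻¹. A share this small carries the scatter of several readings, so cedar tested the limb only weakly and could not confirm it.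

3. In elm I took X as used by 15.0 h. The share of the Z present that leaves per hour by the balance, my shedding constant, was then 0.0561 h⁻¹, far above the limb.

4. One of the two cheated. At the limb constant, 34.1 % of X would have sat unused while Z fell, in a flask hotter and richer in J than cedar. So I judged the limb to be a late net fall, with Z nearing a balance against what it sheds. My own reckoning put alpha and zeta near elm's last reading, 45 %.

5. The forecast differed. It said “Z itself decays” and gave alpha 26 %, beta 49 %, zeta 44 % and gamma 61 %, with gamma highest.

6. The flasks gave alpha 53.6 %, beta 50.5 %, zeta 54.7 % and gamma 74.8 %, so gamma stood highest.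

    X + J → G + Z (k = 14.7 L mol⁻¹ h⁻¹, Ea = 57.0 kJ mol⁻¹)
    X + G → Z + G, rate k2*[G]*[X] (k = 10400 L mol⁻¹ h⁻¹, Ea = 48.0 kJ mol⁻¹)
    Z + G → X + G, rate k3*[G] as long as [Z] is above zero (k = 27.6 h⁻¹, Ea = 95.0 kJ mol⁻¹)
    2 J ⇌ E, settled at all times (K = 1700 L mol⁻¹, ΔH = −41.0 kJ mol⁻¹)
    Z + J ⇌ L + J, rate k5*[J]*[Z] forward; the back reaction follows from the equilibrium constant (K = 0.790, k = 1140 L mol⁻¹ h⁻¹, Ea = 50.0 kJ mol⁻¹, ΔH = −23.0 kJ mol⁻¹)
    (constants at 80 °C)

The path from Z to L, both ways, is the main reason: alpha ended at 53.6 %, and without that path it ended at 94.7 %. Reckoned from L gained, alpha's shedding constant was 0.0662 h⁻¹ between 2.50 h and 12.5 h, beside elm's 0.0561 h⁻¹. It was then 0.00620 h⁻¹ up to 25.0 h. Over the same two spans, zeta's went from 0.0614 h⁻¹ to 0.0210 h⁻¹.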